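Cuts: the four phenols are masked as MOM ethers. Ring C is then cut at O1–C2 and C4–C4a together. This leaves ring A as a 2-bromo-6-prenylphenol and ring B, with the chain C2–C3–C4, as a trans-epoxy N-acylpyrrole, which is cut further at C2=C3 (Wittig) and at the three side-chain bonds of ring B.
Enabling feature: O1 and C4a are neighbours on the phloroglucinol ring A and can act together as an ortho-lithiated phenoxide. C4 (acyl carbon) and C2 (benzylic to the 2',4'-dioxygenated ring B, its leaving group being the C3 oxygen held in an oxirane) form the matching 1,3-dielectrophile.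
Forward order: ring B receives 3'-geranyl, 5'-prenyl and CHO by three directed ortho-metalations and is then olefinated and epoxidised. Ring A is brominated on both sides of its one free OH, and one bromine is traded for the 8-prenyl group.
Ring C arises last, in the same operation that joins the two halves; removal of the MOM groups ends the route.
Stereochemistry: C3 comes from a ligand-controlled nucleophilic epoxidation that ignores the isolated alkenes. C2 comes from inversion at the benzylic oxirane carbon and is backed by the thermodynamic 2,3-trans preference.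

Key step: step 12

Abbreviations: MOM = CH3OCH2; prenyl = 3-methylbut-2-en-1-yl; geranyl = (2E)-3,7-dimethylocta-2,6-dien-1-yl; flavonoid numbering (O1, C2 to C8a, primed numbers for ring B) is used for the target and its precursors.
Assumption: the facial sense of the epoxidation in step 8 is taken from the behaviour of β-aryl enones and enoyl pyrroles with (S)-configured binaphthol-type ligands; should the substrate respond in the opposite sense, the equally available (R)-ligand is used.

Step 1
Reactants: 1 resorcinol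
Product: 2 1,3-bis(methoxymethoxy)benzene
Conditions: MOMCl (2.5 equiv), i-Pr2NEt (3 equiv), CH2Cl2, 0 °C → rt
Reagents that add atoms: chloromethyl methyl ether (MOMCl), COCCl
Why: Base-mediated O-alkylation of both phenols with an α-chloro ether is routine, and the MOM groups later serve as directing groups for metalation and as acid-labile masks.

Step 2
Reactants: 2 1,3-bis(methoxymethoxy)benzene; 3 geranyl bromide
Product: 5 2-geranyl-1,3-bis(methoxymethoxy)benzene, via aryllithium 4 (not isolated)
Conditions: n-BuLi (1.1 equiv), THF, 0 °C → rt; CuI (10 mol %), 3, −78 °C → rt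
Reagents that add atoms: none
Why: Directed ortho-metalation takes place at C2 under the cooperative effect of the two flanking MOM ethers, and copper-catalysed allylic substitution at the primary carbon of 3 keeps the E geometry.

Step 3
Reactants: 5 2-geranyl-1,3-bis(methoxymethoxy)benzene; 6 prenyl bromide
Product: 8 2-geranyl-1,3-bis(methoxymethoxy)-4-prenylbenzene, via aryllithium 7 (not isolated)
Conditions: n-BuLi (1.2 equiv), TMEDA, THF, 0 °C; CuI (10 mol %), 6, −78 °C → rt
Reagents that add atoms: none
Why: A second directed ortho-metalation can only go to C4 (equivalent to C6), since kinetic ring lithiation next to the chelating MOM ether should outrun deprotonation of the ArCH2 group, and allylic substitution on 6 gives the linear prenyl isomer.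

Step 4
Reactants: 8 2-geranyl-1,3-bis(methoxymethoxy)-4-prenylbenzene
Product: 10 3-geranyl-2,4-bis(methoxymethoxy)-5-prenylbenzaldehyde, via aryllithium 9 (not isolated)
Conditions: n-BuLi (1.3 equiv), TMEDA, THF, 0 °C; DMF, −78 °C → rt; H2O
Reagents that add atoms: N,N-dimethylformamide (DMF), CN(C)C=O
Why: The one remaining ring position ortho to a MOM ether is lithiated (directed ortho-metalation) and formylated by DMF.

Step 5
Reactants: 11 pyrrole; 12 bromoacetyl bromide
Product: 14 2-bromo-1-(1H-pyrrol-1-yl)ethan-1-one, via sodium pyrrolide 13 (not isolated)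
Conditions: NaH, THF, 0 °C; then added to 12 (1.5 equiv), THF, −78 °C
Reagents that add atoms: none
Why: The ionic sodium salt of pyrrole is acylated on nitrogen by the acyl bromide, which is far more electrophilic than the alkyl bromide, and inverse addition in the cold suppresses a second substitution (N-acylation).

Step 6
Reactants: 14 2-bromo-1-(1H-pyrrol-1-yl)ethan-1-one
Product: 16 1-(1H-pyrrol-1-yl)-2-(triphenyl-λ5-phosphanylidene)ethan-1-one, via phosphonium bromide 15 (not isolated)
Conditions: PPh3, toluene, rt → 40 °C; then 1 M aq NaOH, CH2Cl2, 0 °C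
Reagents that add atoms: triphenylphosphine, c1ccc(cc1)P(c1ccccc1)c1ccccc1
Why: SN2 quaternisation of PPh3 by the α-bromo carbonyl compound and deprotonation of the acidic salt give the stabilised ylide (standard preparation of a Wittig reagent).

Step 7
Reactants: 10 3-geranyl-2,4-bis(methoxymethoxy)-5-prenylbenzaldehyde; 16 1-(1H-pyrrol-1-yl)-2-(triphenyl-λ5-phosphanylidene)ethan-1-one
Product: 17 (2E)-3-[3-geranyl-2,4-bis(methoxymethoxy)-5-prenylphenyl]-1-(1H-pyrrol-1-yl)prop-2-en-1-one
Conditions: toluene, 90 °C
Reagents that add atoms: none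
Why: Wittig olefination with a carbonyl-stabilised ylide is E-selective with aromatic aldehydes and leaves MOM ethers and isolated alkenes alone.

Step 8
Reactants: 17 (2E)-3-[3-geranyl-2,4-bis(methoxymethoxy)-5-prenylphenyl]-1-(1H-pyrrol-1-yl)prop-2-en-1-one
Product: 18 {(2R,3S)-3-[3-geranyl-2,4-bis(methoxymethoxy)-5-prenylphenyl]oxiran-2-yl}(1H-pyrrol-1-yl)methanone
Conditions: Sm(O-i-Pr)3 (5 mol %), (S)-H8-BINOL (5 mol %), Ph3As=O (5 mol %), t-BuOOH (decane), 4 Å MS, THF–toluene, rt
Reagents that add atoms: tert-butyl hydroperoxide, CC(C)(C)OO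
Why: Lanthanide–binaphthoxide-catalysed nucleophilic epoxidation (Weitz–Scheffer type) adds the metal-bound peroxide only to the electron-poor enoyl pyrrole, so the three electron-rich trisubstituted alkenes stay untouched, and the (S)-configured ligand pocket directs attack to the face that gives the trans-(2R,3S)-oxirane.

Step 9
Reactants: 19 phloroglucinol
Product: 20 3,5-bis(methoxymethoxy)phenol
Conditions: MOMCl (2.0 equiv), i-Pr2NEt (2.2 equiv), DMF, 0 °C → rt; chromatography
Reagents that add atoms: chloromethyl methyl ether (MOMCl), COCCl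
Why: Statistical double O-alkylation of the threefold symmetric triol gives the bis-ether, which is separable from the mono- and tris-ethers and has one free oxygen, the later O1.

Step 10
Reactants: 20 3,5-bis(methoxymethoxy)phenol
Product: 21 2,6-dibromo-3,5-bis(methoxymethoxy)phenol
Conditions: NBS (2.0 equiv, slow addition), i-Pr2NH (20 mol %), CH2Cl2, −40 → 0 °C
Reagents that add atoms: N-bromosuccinimide, O=C1CCC(=O)N1Br
Why: In the amine-catalysed ortho-bromination of phenols the amine relays bromine from NBS as an N-bromoamine hydrogen-bonded to the OH group and delivers it to both ortho carbons, which are also less crowded than C4 between the two MOM ethers.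

Step 11
Reactants: 21 2,6-dibromo-3,5-bis(methoxymethoxy)phenol; 6 prenyl bromide
Product: 23 2-bromo-3,5-bis(methoxymethoxy)-6-prenylphenol, via lithiated phenoxide 22 (not isolated)
Conditions: n-BuLi (1.0 equiv), THF, −78 °C; t-BuLi (2.0 equiv), −78 °C; CuI (10 mol %), 6 (1.0 equiv), −78 → −20 °C; AcOH
Reagents that add atoms: none
Why: After deprotonation, bromine–lithium exchange should stop at one of the two equivalent bromines because a second exchange would build a trianion, and the aryllithium carbon is far more nucleophilic toward 6 than the hindered lithium phenoxide oxygen (halogen–metal exchange, copper-catalysed allylic substitution).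

Step 12
Reactants: 23 2-bromo-3,5-bis(methoxymethoxy)-6-prenylphenol; 18 {(2R,3S)-3-[3-geranyl-2,4-bis(methoxymethoxy)-5-prenylphenyl]oxiran-2-yl}(1H-pyrrol-1-yl)methanone
Product: 27 (2R,3R)-2-[3-geranyl-2,4-bis(methoxymethoxy)-5-prenylphenyl]-3-hydroxy-5,7-bis(methoxymethoxy)-8-prenylchroman-4-one, via lithiated phenoxide 24 (not isolated), via pyrrolyl carbinolate 25 (not isolated), via epoxy ketone phenoxide 26 (not isolated)
Conditions: 23 (1.15 equiv), n-BuLi (1.15 equiv) then t-BuLi (2.3 equiv), THF, −78 °C; 18 (1.0 equiv) in THF, −78 → 0 °C; (CF3)2CHOH, 0 °C → rt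
Reagents that add atoms: none
Why: Proposed new method: deprotonation and bromine–lithium exchange turn 23 into the C4a-lithiated O1-phenoxide 24, whose carbanion adds to the activated amide carbonyl of 18 (C4–C4a bond) to give carbinolate 25; on warming 25 expels lithium pyrrolide to leave the 2'-oxido epoxy ketone 26, and once (CF3)2CHOH has protonated the pyrrolide and hydrogen-bonded to the oxirane oxygen, O1 opens the oxirane at C2 (O1–C2 bond). The closest known reaction types are the acylation of aryllithiums by N-acylpyrroles and the cyclisation of 2'-hydroxychalcone epoxides to 2,3-trans-dihydroflavonols; what is new is their merger into a [3+3] annulation between an unprotected ortho-lithiated phenoxide and an epoxy acyl donor. Ring C closes in the 6-endo-tet mode, favoured over 5-exo attack at C3 because C2 is benzylic to the 2',4'-dialkoxy ring B and takes up the developing positive charge, whereas C3 is deactivated by the adjacent carbonyl group. C3 keeps the R configuration of its oxirane carbon because its C–O bond is never broken, and C2 becomes R through inversion at the S-configured benzylic oxirane carbon, the diequatorial 2,3-trans product also being the more stable one. The step needs the 8-prenyl and not the 6-prenyl regioisomer, which is secured because bromine marks C4a and O1 is the only unmasked oxygen of ring A, and it needs carbonyl addition ahead of any attack on oxirane, MOM ethers or alkenes, which is secured by forming 24 before 18 is added and by the low temperature.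

Step 13
Reactants: 27 (2R,3R)-2-[3-geranyl-2,4-bis(methoxymethoxy)-5-prenylphenyl]-3-hydroxy-5,7-bis(methoxymethoxy)-8-prenylchroman-4-one
Product: 28 (2R,3R)-2-[3-geranyl-2,4-dihydroxy-5-prenylphenyl]-3,5,7-trihydroxy-8-prenylchroman-4-one (target)
Conditions: HCl (ca. 1 M in MeOH), 0 °C → rt, under argon
Reagents that add atoms: none
Why: Acid-catalysed transacetalisation of aryl MOM ethers in methanol is the standard last step for prenylated flavonoids and is run cold, dilute and short so that the ortho-prenyl and ortho-geranyl phenols do not close to chromans, while C3 is untouched and any reversible opening at C2 allowed by the free 2',4'-dihydroxy ring B drains to the more stable 2,3-trans isomer.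

Compound list
1 | resorcinol | Oc1cccc(O)c1 | starting material
2 | 1,3-bis(methoxymethoxy)benzene | COCOc1cccc(OCOC)c1 | intermediate
3 | geranyl bromide, (2E)-1-bromo-3,7-dimethylocta-2,6-diene | CC(C)=CCC/C(C)=C/CBr | starting material
4 | 2-lithio-1,3-bis(methoxymethoxy)benzene | [Li]c1c(OCOC)cccc1OCOC | intermediate
5 | 2-geranyl-1,3-bis(methoxymethoxy)benzene | CC(C)=CCC/C(C)=C/Cc1c(OCOC)cccc1OCOC | intermediate
6 | prenyl bromide, 1-bromo-3-methylbut-2-ene | CC(C)=CCBr | starting material
7 | 2-geranyl-4-lithio-1,3-bis(methoxymethoxy)benzene | CC(C)=CCC/C(C)=C/Cc1c(OCOC)c([Li])ccc1OCOC | intermediate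
8 | 2-geranyl-1,3-bis(methoxymethoxy)-4-prenylbenzene | CC(C)=CCC/C(C)=C/Cc1c(OCOC)c(CC=C(C)C)ccc1OCOC | intermediate
9 | 6-lithio derivative of 8 | CC(C)=CCC/C(C)=C/Cc1c(OCOC)c(CC=C(C)C)cc([Li])c1OCOC | intermediate
10 | 3-geranyl-2,4-bis(methoxymethoxy)-5-prenylbenzaldehyde | CC(C)=CCC/C(C)=C/Cc1c(OCOC)c(CC=C(C)C)cc(C=O)c1OCOC | intermediate
11 | pyrrole | c1cc[nH]c1 | starting material
12 | bromoacetyl bromide | O=C(Br)CBr | starting material
13 | sodium pyrrolide | [Na+].c1cc[n-]c1 | intermediate
14 | 2-bromo-1-(1H-pyrrol-1-yl)ethan-1-one | O=C(CBr)n1cccc1 | intermediate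
15 | [2-oxo-2-(1H-pyrrol-1-yl)ethyl]triphenylphosphonium bromide | [Br-].O=C(C[P+](c1ccccc1)(c1ccccc1)c1ccccc1)n1cccc1 | intermediate
16 | 1-(1H-pyrrol-1-yl)-2-(triphenyl-λ5-phosphanylidene)ethan-1-one | O=C(C=P(c1ccccc1)(c1ccccc1)c1ccccc1)n1cccc1 | intermediate
17 | (2E)-3-[3-geranyl-2,4-bis(methoxymethoxy)-5-prenylphenyl]-1-(1H-pyrrol-1-yl)prop-2-en-1-one | CC(C)=CCC/C(C)=C/Cc1c(OCOC)c(CC=C(C)C)cc(/C=C/C(=O)n2cccc2)c1OCOC | intermediate
18 | {(2R,3S)-3-[3-geranyl-2,4-bis(methoxymethoxy)-5-prenylphenyl]oxiran-2-yl}(1H-pyrrol-1-yl)methanone | CC(C)=CCC/C(C)=C/Cc1c(OCOC)c(CC=C(C)C)cc([C@@H]2O[C@H]2C(=O)n2cccc2)c1OCOC | intermediate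
19 | phloroglucinol | Oc1cc(O)cc(O)c1 | starting material
20 | 3,5-bis(methoxymethoxy)phenol | COCOc1cc(O)cc(OCOC)c1 | intermediate
21 | 2,6-dibromo-3,5-bis(methoxymethoxy)phenol | COCOc1cc(OCOC)c(Br)c(O)c1Br | intermediate
22 | lithium 2-bromo-6-lithio-3,5-bis(methoxymethoxy)phenoxide | [Li+].[Li]c1c([O-])c(Br)c(OCOC)cc1OCOC | intermediate
23 | 2-bromo-3,5-bis(methoxymethoxy)-6-prenylphenol | COCOc1cc(OCOC)c(CC=C(C)C)c(O)c1Br | intermediate
24 | lithium 2-lithio-3,5-bis(methoxymethoxy)-6-prenylphenoxide | [Li+].[Li]c1c([O-])c(CC=C(C)C)c(OCOC)cc1OCOC | intermediate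
25 | dilithium salt of the adduct of 24 to the carbonyl group of 18 (aryl, pyrrol-1-yl and oxiranyl on the carbinolate carbon, oxirane as in 18) | CC(C)=CCC/C(C)=C/Cc1c(OCOC)c(CC=C(C)C)cc([C@@H]2O[C@H]2C([O-])(n2cccc2)c2c([O-])c(CC=C(C)C)c(OCOC)cc2OCOC)c1OCOC.[Li+].[Li+] | intermediate
26 | lithium 2-{[(2R,3S)-3-aryloxiran-2-yl]carbonyl}-3,5-bis(methoxymethoxy)-6-prenylphenoxide (aryl = 3-geranyl-2,4-bis(methoxymethoxy)-5-prenylphenyl) | CC(C)=CCC/C(C)=C/Cc1c(OCOC)c(CC=C(C)C)cc([C@@H]2O[C@H]2C(=O)c2c([O-])c(CC=C(C)C)c(OCOC)cc2OCOC)c1OCOC.[Li+] | intermediate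
27 | (2R,3R)-2-[3-geranyl-2,4-bis(methoxymethoxy)-5-prenylphenyl]-3-hydroxy-5,7-bis(methoxymethoxy)-8-prenylchroman-4-one | CC(C)=CCC/C(C)=C/Cc1c(OCOC)c(CC=C(C)C)cc([C@H]2Oc3c(CC=C(C)C)c(OCOC)cc(OCOC)c3C(=O)[C@@H]2O)c1OCOC | intermediate
28 | (2R,3R)-2-[3-geranyl-2,4-dihydroxy-5-prenylphenyl]-3,5,7-trihydroxy-8-prenylchroman-4-one | CC(C)=CCC/C(C)=C/Cc1c(O)c(CC=C(C)C)cc([C@H]2Oc3c(CC=C(C)C)c(O)cc(O)c3C(=O)[C@@H]2O)c1O | target

Total step count: 13. Longest linear sequence: 8 steps (steps 1, 2, 3, 4, 7, 8, 12, 13).

Steps most likely to fail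

Step 12 (labelled step). Several processes could spoil it.
- The aryllithium may abstract the oxirane C–H of 18 instead of adding to the carbonyl group.
- The pyrrolyl carbinolate may break down slowly.
- Ring closure may drift to the 5-exo mode.
- Liberated pyrrole may capture the activated benzylic carbon.
- The basic medium may enolise C3.

The fallback uses known chemistry throughout. It sets out from 23 and 10 and comes back to the route at 27. It builds the aryl ketone first and the C2–C3 unit by aldol chemistry. Compound 23 is O-allylated (allyl bromide, K2CO3, DMF) to the allyl ether F1. Bromine–lithium exchange (t-BuLi, THF, −78 °C) gives the aryllithium F2, which is acylated by N-methoxy-N-methylacetamide to the acetophenone F3. Claisen–Schmidt condensation with 10 (KOH, EtOH, rt) gives the chalcone F4. Juliá–Colonna epoxidation (poly-L-leucine, urea–H2O2, DBU, THF) is again blind to the isolated alkenes and should give the (2R,3S)-epoxide F5. Deallylation with Pd(PPh3)4 and morpholine then frees O1 alone. The resulting 2'-hydroxy epoxy ketone F6 closes under weakly acidic conditions (pyridinium tosylate or (CF3)2CHOH), in the established way of 2'-hydroxychalcone epoxides, to 27.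

Step 8. Peroxide addition to the electron-rich, ortho-substituted cinnamoyl system may be slow. The Lewis-acidic catalyst may open the labile benzylic oxirane, and facial selectivity may be poor. The fallback moves to iminium catalysis at the aldehyde oxidation level. It sets out from 10 and 23 and comes back at 27. Wittig reaction of 10 with Ph3P=CHCHO (toluene, 80 °C) gives the enal F7. Epoxidation with aqueous H2O2 under (R)-2-{bis[3,5-bis(trifluoromethyl)phenyl](trimethylsilyloxy)methyl}pyrrolidine (10 mol %, CH2Cl2) should give the (2R,3S)-epoxy aldehyde F8. Addition of 24 (generated from 23 as in step 12) at −78 °C gives the epoxy carbinol F9, which is not isolated. It closes in (CF3)2CHOH to the (2R,3S)-flavan-3,4-diol F10, a mixture at C4. Selective oxidation of the benzylic C4 carbinol (MnO2, CH2Cl2) leads to 27.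

Step 10. Bromine may compete for C4, which is para to the OH group and lies between the two MOM ethers, and scramble the substitution pattern. The fallback removes the regiochemical question from the bromination. It sets out from 20 and comes back at 21. Exhaustive bromination (NBS, 3 equiv, CH2Cl2, 0 °C) gives the tribromide F11. n-BuLi (2 equiv, THF, −78 °C) first deprotonates the phenol. It then exchanges the bromine that is flanked by two chelating MOM ethers and lies farthest from the phenoxide charge, giving the C4-lithiated phenoxide F12. A quench with AcOH gives 21.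

Further compounds
F1 | step 12 | 1-(allyloxy)-2-bromo-3,5-bis(methoxymethoxy)-6-prenylbenzene | C=CCOc1c(Br)c(OCOC)cc(OCOC)c1CC=C(C)C
F2 | step 12 | 2-lithio analogue of F1 (lithium in place of bromine) | C=CCOc1c([Li])c(OCOC)cc(OCOC)c1CC=C(C)C
F3 | step 12 | 1-[2-(allyloxy)-4,6-bis(methoxymethoxy)-3-prenylphenyl]ethan-1-one | CC(=O)c1c(OCC=C)c(CC=C(C)C)c(OCOC)cc1OCOC
F4 | step 12 | (2E)-1-[2-(allyloxy)-4,6-bis(methoxymethoxy)-3-prenylphenyl]-3-[3-geranyl-2,4-bis(methoxymethoxy)-5-prenylphenyl]prop-2-en-1-one | CC(C)=CCC/C(C)=C/Cc1c(OCOC)c(CC=C(C)C)cc(/C=C/C(=O)c2c(OCC=C)c(CC=C(C)C)c(OCOC)cc2OCOC)c1OCOC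
F5 | step 12 | [2-(allyloxy)-4,6-bis(methoxymethoxy)-3-prenylphenyl]{(2R,3S)-3-[3-geranyl-2,4-bis(methoxymethoxy)-5-prenylphenyl]oxiran-2-yl}methanone | CC(C)=CCC/C(C)=C/Cc1c(OCOC)c(CC=C(C)C)cc([C@@H]2O[C@H]2C(=O)c2c(OCC=C)c(CC=C(C)C)c(OCOC)cc2OCOC)c1OCOC
F6 | step 12 | {(2R,3S)-3-[3-geranyl-2,4-bis(methoxymethoxy)-5-prenylphenyl]oxiran-2-yl}[2-hydroxy-4,6-bis(methoxymethoxy)-3-prenylphenyl]methanone | CC(C)=CCC/C(C)=C/Cc1c(OCOC)c(CC=C(C)C)cc([C@@H]2O[C@H]2C(=O)c2c(O)c(CC=C(C)C)c(OCOC)cc2OCOC)c1OCOC
F7 | step 8 | (2E)-3-[3-geranyl-2,4-bis(methoxymethoxy)-5-prenylphenyl]prop-2-enal | CC(C)=CCC/C(C)=C/Cc1c(OCOC)c(CC=C(C)C)cc(/C=C/C=O)c1OCOC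
F8 | step 8 | (2R,3S)-3-[3-geranyl-2,4-bis(methoxymethoxy)-5-prenylphenyl]oxirane-2-carbaldehyde | CC(C)=CCC/C(C)=C/Cc1c(OCOC)c(CC=C(C)C)cc([C@@H]2O[C@H]2C=O)c1OCOC
F9 | step 8 | 2-{hydroxy[3-aryloxiran-2-yl]methyl}-3,5-bis(methoxymethoxy)-6-prenylphenol (oxirane as in F8, carbinol carbon undefined) | CC(C)=CCC/C(C)=C/Cc1c(OCOC)c(CC=C(C)C)cc([C@@H]2O[C@H]2C(O)c2c(O)c(CC=C(C)C)c(OCOC)cc2OCOC)c1OCOC
F10 | step 8 | (2R,3S)-2-[3-geranyl-2,4-bis(methoxymethoxy)-5-prenylphenyl]-5,7-bis(methoxymethoxy)-8-prenylchromane-3,4-diol (C4 undefined) | CC(C)=CCC/C(C)=C/Cc1c(OCOC)c(CC=C(C)C)cc([C@H]2Oc3c(CC=C(C)C)c(OCOC)cc(OCOC)c3C(O)[C@@H]2O)c1OCOC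
F11 | step 10 | 2,4,6-tribromo-3,5-bis(methoxymethoxy)phenol | COCOc1c(Br)c(O)c(Br)c(OCOC)c1Br
F12 | step 10 | lithium 2,6-dibromo-4-lithio-3,5-bis(methoxymethoxy)phenoxide | [Li+].[Li]c1c(OCOC)c(Br)c([O-])c(Br)c1OCOC
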